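**Retrosynthetic overview**
- The target comes from a protected cyclohexene by PMB removal, dibenzoylation of O3 and O7 (the CH2O arm), and final acid cleavage of a 1,2-acetonide and a 4-O-silyl ether.
- The cyclohexene is the only carbocycle and is closed late by ring-closing metathesis (C5=C6) of an octa-1,7-diene. The two dioxolane rings are made in the first step and serve as protecting groups.
- The two vinyl groups are grown from the two ends of a branched L-gulose: Wittig methylenation of the lactol carbon (gives C6) and one-carbon homologation of the terminal epoxide (gives C5).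
- Key C–C bond: C1–C7, formed by an intermolecular crossed aldol between the enolate of L-gulose diacetonide and formaldehyde, which creates the quaternary C1. C2, C3 and C4 are C3, C4 and C5 of L-gulono-1,4-lactone.

Abbreviations: TBS = tert-butyldimethylsilyl, PMB = 4-methoxybenzyl, Bz = benzoyl. Ring numbering of the target (C1 quaternary, C7 = CH2O arm) is used for the cyclohexenes.

Assumption: lactols 3, 5 and 6 are anomeric mixtures (anomeric centre left undefined in their SMILES) that react through their open-chain hydroxy-aldehyde tautomers, which are not numbered separately.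

**Route**

Step 1
Reactants: 1 L-gulono-1,4-lactone
Product: 2 2,3:5,6-di-O-isopropylidene-L-gulono-1,4-lactone
Conditions: Me2C(OMe)2, TsOH·H2O (cat.), acetone, rt
Reagents that add atoms: 2,2-dimethoxypropane COC(C)(C)OC
Why: Acid-catalysed acetonide formation (transacetalisation) closes dioxolanes on the cis-2,3-diol and on the terminal 5,6-diol without touching any stereocentre.

Step 2
Reactants: 2 2,3:5,6-di-O-isopropylidene-L-gulono-1,4-lactone
Product: 3 2,3:5,6-di-O-isopropylidene-L-gulofuranose
Conditions: iBu2AlH, CH2Cl2, −78 °C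
Reagents that add atoms: none
Why: Partial lactone reduction stops at the lactol because the tetrahedral aluminium lactolate survives at −78 °C until work-up; the four stereocentres are untouched and the new anomeric centre is of no consequence.

Step 3
Reactants: 3 2,3:5,6-di-O-isopropylidene-L-gulofuranose; 4 formaldehyde
Product: 5 2-C-(hydroxymethyl)-2,3:5,6-di-O-isopropylidene-L-gulofuranose
Conditions: 4 as 37% aqueous solution (excess), K2CO3, MeOH, 65 °C
Reagents that add atoms: none
Why: Intermolecular crossed aldol (Ho-type hydroxymethylation): K2CO3 enolises the open-chain aldehyde at C2 and the enolate adds to formaldehyde on the dioxolane face anti to the C4 substituent, the only mode that lets the aldehyde reclose to the cis-fused furanose, so the new quaternary centre (future C1) has its oxygen cis to that of future C2 and its CH2OH trans to future C3.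

Step 4
Reactants: 5 2-C-(hydroxymethyl)-2,3:5,6-di-O-isopropylidene-L-gulofuranose
Product: 6 2-C-[(tert-butyldimethylsilyloxy)methyl]-2,3:5,6-di-O-isopropylidene-L-gulofuranose
Conditions: TBSCl, imidazole, CH2Cl2, 0 °C to rt
Reagents that add atoms: tert-butyldimethylsilyl chloride CC(C)(C)[Si](C)(C)Cl
Why: Chemoselective silylation of the primary alcohol over the hemiacetal hydroxyl caps the aldol hydroxyl so that base cannot trigger retro-aldol loss of formaldehyde in the olefination.

Step 5
Reactants: 6 2-C-[(tert-butyldimethylsilyloxy)methyl]-2,3:5,6-di-O-isopropylidene-L-gulofuranose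
Product: 8 1,2-dideoxy-3-C-(hydroxymethyl)-3,4:6,7-di-O-isopropylidene-L-gulo-hept-1-enitol, via silyl ether alkene 7 (not isolated)
Conditions: Ph3PCH3Br, KOtBu, THF, 0 to 50 °C; then Bu4NF, rt
Reagents that add atoms: methyltriphenylphosphonium bromide C[P+](c1ccccc1)(c1ccccc1)c1ccccc1.[Br-]
Why: Wittig methylenation of the ring-opened aldehyde, which has no α-hydrogen and cannot epimerise, installs the vinyl group (future C6) and frees O5 (future O3), and fluoride then removes the silyl group in the same flask.

Step 6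
Reactants: 8 1,2-dideoxy-3-C-(hydroxymethyl)-3,4:6,7-di-O-isopropylidene-L-gulo-hept-1-enitol
Product: 9 bis-PMB ether of 8 (5-O-PMB and PMB-oxymethyl at C3)
Conditions: NaH, PMBCl, Bu4NI (cat.), DMF, 0 °C to rt
Reagents that add atoms: 4-methoxybenzyl chloride COc1ccc(CCl)cc1
Why: Williamson etherification converts the two free hydroxyls (future O3 and O7, the positions that will carry the benzoates) into base-stable PMB ethers with no stereocentre involved.

Step 7
Reactants: 9 bis-PMB ether
Product: 10 6,7-diol (3,4-acetonide retained)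
Conditions: AcOH/H2O (4:1), rt
Reagents that add atoms: none
Why: Selective acetal hydrolysis, since the terminal dioxolane is cleaved much faster than the hindered dioxolane on the fully substituted carbon and PMB ethers are stable to aqueous acetic acid.

Step 8
Reactants: 10 6,7-diol
Product: 12 6,7-epoxide, via primary tosylate 11 (not isolated)
Conditions: NaH, 1-(p-toluenesulfonyl)imidazole, THF, 0 °C to rt
Reagents that add atoms: none
Why: One-pot selective sulfonylation of the primary alkoxide followed by intramolecular Williamson displacement gives the terminal epoxide, and because the C–O bond at the secondary carbon (future C4) is never broken its configuration is retained.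

Step 9
Reactants: 12 6,7-epoxide
Product: 13 octa-1,7-dien-6-ol (allylic alcohol)
Conditions: Me3S+ I− (excess), n-BuLi, THF, −10 °C to rt
Reagents that add atoms: trimethylsulfonium iodide C[S+](C)C.[I-]
Why: One-carbon epoxide homologation with dimethylsulfonium methylide: the ylide opens the epoxide at its CH2 terminus and the resulting oxido sulfonium salt loses Me2S by ylide-mediated elimination to give the vinyl carbinol, with the carbinol centre (future C4) untouched.

Step 10
Reactants: 13 allylic alcohol
Product: 14 6-O-TBS octa-1,7-diene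
Conditions: TBSOTf, 2,6-lutidine, CH2Cl2, −78 to 0 °C
Reagents that add atoms: tert-butyldimethylsilyl trifluoromethanesulfonate CC(C)(C)[Si](C)(C)OS(=O)(=O)C(F)(F)F
Why: Silylation masks the future 4-OH so that later only the two PMB-protected hydroxyls are exposed for benzoylation, and TBS is chosen because it falls in the final acid step.

Step 11
Reactants: 14 6-O-TBS octa-1,7-diene
Product: 15 protected cyclohexene (1β,2β-acetonide, 3α-OPMB, 4β-OTBS, 1α-CH2OPMB)
Conditions: second-generation Grubbs catalyst [(H2IMes)(PCy3)Cl2Ru=CHPh] (5 mol %), CH2Cl2 (5 mM), 40 °C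
Reagents that add atoms: none
Why: Ring-closing metathesis of the 1,7-diene, helped by the dioxolane holding the vinyl group on C1 and the C3 chain cis, forms the C5=C6 bond of the six-membered ring with loss of ethylene and leaves all stereocentres untouched.

Step 12
Reactants: 15 protected cyclohexene
Product: 16 diol (free 3α-OH and CH2OH)
Conditions: DDQ, CH2Cl2/aq. NaH2PO4–Na2HPO4 buffer (pH 7), 0 °C to rt
Reagents that add atoms: none
Why: Oxidative PMB cleavage (hydride abstraction by DDQ, then hydrolysis of the oxocarbenium ions) frees exactly the two hydroxyls to be benzoylated while the silyl ether, acetonide and alkene are inert.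

Step 13
Reactants: 16 diol
Product: 17 dibenzoate
Conditions: BzCl, pyridine, DMAP (cat.), CH2Cl2, 0 °C to rt
Reagents that add atoms: benzoyl chloride O=C(Cl)c1ccccc1
Why: DMAP-catalysed acylation (nucleophilic catalysis) esterifies the only two free hydroxyls, the primary C7 alcohol and the secondary C3 alcohol.

Step 14
Reactants: 17 dibenzoate
Product: 18 1alpha-benzoyloxymethyl-3alpha-benzoyloxycyclohex-5-en-1beta,2beta,4beta-triol
Conditions: CF3CO2H/H2O (9:1), 0 °C to rt
Reagents that add atoms: none
Why: Acid hydrolysis removes the acetonide and the silyl ether in one operation while the benzoates survive and migrate only slowly in cold acid, so all four stereocentres are delivered unchanged.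

**Compound list**

1 | L-gulono-1,4-lactone | O=C1O[C@H]([C@@H](O)CO)[C@H](O)[C@@H]1O | starting material
2 | 2,3:5,6-di-O-isopropylidene-L-gulono-1,4-lactone | O=C1O[C@H]([C@@H]2COC(C)(C)O2)[C@@H]2OC(C)(C)O[C@H]12 | intermediate
3 | 2,3:5,6-di-O-isopropylidene-L-gulofuranose (anomeric mixture) | OC1O[C@H]([C@@H]2COC(C)(C)O2)[C@@H]2OC(C)(C)O[C@H]12 | intermediate
4 | formaldehyde | C=O | starting material
5 | 2-C-(hydroxymethyl)-2,3:5,6-di-O-isopropylidene-L-gulofuranose (anomeric mixture) | OC1O[C@H]([C@@H]2COC(C)(C)O2)[C@@H]2OC(C)(C)O[C@]12CO | intermediate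
6 | 2-C-[(tert-butyldimethylsilyloxy)methyl]-2,3:5,6-di-O-isopropylidene-L-gulofuranose (anomeric mixture) | OC1O[C@H]([C@@H]2COC(C)(C)O2)[C@@H]2OC(C)(C)O[C@]12CO[Si](C)(C)C(C)(C)C | intermediate
7 | 3-C-[(tert-butyldimethylsilyloxy)methyl]-1,2-dideoxy-3,4:6,7-di-O-isopropylidene-L-gulo-hept-1-enitol | CC(C)(C)[Si](C)(C)OC[C@]1(C=C)OC(C)(C)O[C@H]1[C@H](O)[C@@H]1COC(C)(C)O1 | intermediate
8 | 1,2-dideoxy-3-C-(hydroxymethyl)-3,4:6,7-di-O-isopropylidene-L-gulo-hept-1-enitol | OC[C@]1(C=C)OC(C)(C)O[C@H]1[C@H](O)[C@@H]1COC(C)(C)O1 | intermediate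
9 | 1,2-dideoxy-3,4:6,7-di-O-isopropylidene-5-O-(4-methoxybenzyl)-3-C-[(4-methoxybenzyloxy)methyl]-L-gulo-hept-1-enitol | COc1ccc(COC[C@]2(C=C)OC(C)(C)O[C@H]2[C@H](OCc2ccc(OC)cc2)[C@@H]2COC(C)(C)O2)cc1 | intermediate
10 | 1,2-dideoxy-3,4-O-isopropylidene-5-O-(4-methoxybenzyl)-3-C-[(4-methoxybenzyloxy)methyl]-L-gulo-hept-1-enitol (free 6,7-diol) | COc1ccc(COC[C@]2(C=C)OC(C)(C)O[C@H]2[C@H](OCc2ccc(OC)cc2)[C@@H](O)CO)cc1 | intermediate
11 | 7-O-(p-toluenesulfonyl) derivative of 10 | COc1ccc(COC[C@]2(C=C)OC(C)(C)O[C@H]2[C@H](OCc2ccc(OC)cc2)[C@@H](O)COS(=O)(=O)c2ccc(C)cc2)cc1 | intermediate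
12 | 6,7-anhydro-1,2-dideoxy-3,4-O-isopropylidene-5-O-(4-methoxybenzyl)-3-C-[(4-methoxybenzyloxy)methyl]-L-gulo-hept-1-enitol | COc1ccc(COC[C@]2(C=C)OC(C)(C)O[C@H]2[C@H](OCc2ccc(OC)cc2)[C@@H]2CO2)cc1 | intermediate
13 | 1,2,7,8-tetradeoxy-3,4-O-isopropylidene-5-O-(4-methoxybenzyl)-3-C-[(4-methoxybenzyloxy)methyl]-L-gulo-octa-1,7-dienitol (free 6-OH) | COc1ccc(COC[C@]2(C=C)OC(C)(C)O[C@H]2[C@H](OCc2ccc(OC)cc2)[C@@H](O)C=C)cc1 | intermediate
14 | 6-O-(tert-butyldimethylsilyl) ether of 13 | COc1ccc(COC[C@]2(C=C)OC(C)(C)O[C@H]2[C@H](OCc2ccc(OC)cc2)[C@@H](O[Si](C)(C)C(C)(C)C)C=C)cc1 | intermediate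
15 | 4beta-(tert-butyldimethylsilyloxy)-1beta,2beta-(isopropylidenedioxy)-3alpha-(4-methoxybenzyloxy)-1alpha-[(4-methoxybenzyloxy)methyl]cyclohex-5-ene | COc1ccc(COC[C@@]23C=C[C@H](O[Si](C)(C)C(C)(C)C)[C@@H](OCc4ccc(OC)cc4)[C@@H]2OC(C)(C)O3)cc1 | intermediate
16 | 4beta-(tert-butyldimethylsilyloxy)-1alpha-(hydroxymethyl)-1beta,2beta-(isopropylidenedioxy)cyclohex-5-en-3alpha-ol | OC[C@@]12C=C[C@H](O[Si](C)(C)C(C)(C)C)[C@@H](O)[C@@H]1OC(C)(C)O2 | intermediate
17 | 3alpha-benzoyloxy-1alpha-(benzoyloxymethyl)-4beta-(tert-butyldimethylsilyloxy)-1beta,2beta-(isopropylidenedioxy)cyclohex-5-ene | O=C(OC[C@@]12C=C[C@H](O[Si](C)(C)C(C)(C)C)[C@@H](OC(=O)c3ccccc3)[C@@H]1OC(C)(C)O2)c1ccccc1 | intermediate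
18 | 1alpha-benzoyloxymethyl-3alpha-benzoyloxycyclohex-5-en-1beta,2beta,4beta-triol | O=C(OC[C@@]1(O)C=C[C@H](O)[C@@H](OC(=O)c2ccccc2)[C@@H]1O)c1ccccc1 | target

**Summary**

Total step count: 14.
Longest linear sequence: 14 steps (1 to 18; formaldehyde 4 enters in step 3).

The three steps most likely to fail, each with a fallback:

Olefination of the hindered lactol (step 5). The aldehyde of 6 sits on a fully substituted carbon, so the phosphorus ylide may react slowly or incompletely. The fallback replaces the Wittig reaction by a Peterson olefination and sets out from 6. Me3SiCH2MgCl (THF, 0 °C to rt) adds to the open-chain aldehyde and gives the β-hydroxysilane F1 as a mixture of carbinol epimers, which does not matter. KH in THF then causes syn-elimination of silanolate and gives the silyl ether alkene 7, where the route is rejoined; Bu4NF gives 8 as before.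

Epoxide homologation (step 9). If the sulfonium ylide gives poor conversion of 12, the vinyl group is built by oxidation and olefination instead, setting out from diol 10. TBSOTf/2,6-lutidine gives the bis-silyl ether F2. HF·pyridine in THF/pyridine at 0 °C removes only the primary silyl group and gives the primary alcohol F3. Dess–Martin periodinane in CH2Cl2 gives the α-silyloxy aldehyde F4, which is methylenated with Ph3PCH3Br/KN(SiMe3)2 in THF at −78 °C. This gives diene 14, where the route is rejoined; compounds 11 to 13 are bypassed.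

Ring-closing metathesis (step 11). Both alkenes of 14 are flanked by substituted allylic carbons, one of them carrying the bulky silyl ether, so ring closure may be sluggish. The fallback changes the order of events and closes the ring on the free allylic alcohol, whose hydroxyl speeds up metathesis. Setting out from 13, the second-generation Grubbs catalyst in CH2Cl2 at 40 °C gives the cyclohexenol F5. Silylation with TBSOTf/2,6-lutidine then gives 15, where the route is rejoined.

**Further compounds**

F1 | step 5 | 3-C-[(tert-butyldimethylsilyloxy)methyl]-1-deoxy-3,4:6,7-di-O-isopropylidene-1-(trimethylsilyl)heptitol, L-gulo configuration at C3 to C6, both C2 epimers | CC(C)(C)[Si](C)(C)OC[C@]1(C(O)C[Si](C)(C)C)OC(C)(C)O[C@H]1[C@H](O)[C@@H]1COC(C)(C)O1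
F2 | step 9 | 6,7-bis-O-(tert-butyldimethylsilyl)-1,2-dideoxy-3,4-O-isopropylidene-5-O-(4-methoxybenzyl)-3-C-[(4-methoxybenzyloxy)methyl]-L-gulo-hept-1-enitol | COc1ccc(COC[C@]2(C=C)OC(C)(C)O[C@H]2[C@H](OCc2ccc(OC)cc2)[C@@H](O[Si](C)(C)C(C)(C)C)CO[Si](C)(C)C(C)(C)C)cc1
F3 | step 9 | 6-O-(tert-butyldimethylsilyl)-1,2-dideoxy-3,4-O-isopropylidene-5-O-(4-methoxybenzyl)-3-C-[(4-methoxybenzyloxy)methyl]-L-gulo-hept-1-enitol (free 7-OH) | COc1ccc(COC[C@]2(C=C)OC(C)(C)O[C@H]2[C@H](OCc2ccc(OC)cc2)[C@@H](O[Si](C)(C)C(C)(C)C)CO)cc1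
F4 | step 9 | C7 aldehyde obtained from F3 (6-O-TBS, 7-oxo) | COc1ccc(COC[C@]2(C=C)OC(C)(C)O[C@H]2[C@H](OCc2ccc(OC)cc2)[C@@H](O[Si](C)(C)C(C)(C)C)C=O)cc1
F5 | step 11 | 1beta,2beta-(isopropylidenedioxy)-3alpha-(4-methoxybenzyloxy)-1alpha-[(4-methoxybenzyloxy)methyl]cyclohex-5-en-4beta-ol | COc1ccc(COC[C@@]23C=C[C@H](O)[C@@H](OCc4ccc(OC)cc4)[C@@H]2OC(C)(C)O3)cc1
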